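## The problem

The target 20 is a tetracyclic depsidone. A pentasubstituted benzoate (ring A, primed locants: C1' carries the carboxyl carbon, C2' the ether oxygen, C3' the formyl group, C4' a hydroxyl, C6' a methyl) is tied twice to a hexasubstituted benzene (ring B, chromanone numbering). The ties are the diaryl ether C2'–O–C7 and the ester from the C1' carboxyl to the C6 oxygen, so a seven-membered dioxepinone lies between the arenes, and ring B is also fused to a 2,2-dimethyl-2,3-dihydropyran-4-one (ring C: O1, C2, C3, C4 ketone). There is no stereogenic centre, so every difficulty is positional. Ring B carries four adjacent oxygens (C6, C7, C8, C8a) that end as lactone oxygen, ether oxygen, free phenol and ring C oxygen, and each must be told apart from its neighbours; ring A needs its formyl group between two oxygens. The diaryl ether is flanked by two oxygen substituents in ring B and by the carboxyl in ring A, the least favourable case for a metal-mediated ether coupling. Several groups limit the reagents: the salicylaldehyde, the aryl ester of the seven-membered ring (opened by nucleophiles; in its open form ring A can migrate between the C7 and C6 oxygens by Smiles rearrangement under base), the β-aryloxy ketone of ring C (retro-oxa-Michael opening and retro-aldol loss of acetone in hot alkali) and the electron-rich phenols. The enabling feature is that ring A (carboxyl at C1', oxygen at C2' and C4', methyl at C6', hydrogen at C3' and C5') is what a 6-methyl-2-pyranone-5-carboxylate with an oxygen at pyranone C4 gives with the two carbons of a ketene acetal after cycloaddition and loss of CO2; that C4 oxygen can be brought in as the C7 phenoxide of ring B by addition–elimination. Ring B has the oxygen and methyl pattern of commercial coenzyme Q0 (5), whose single free ring position is where ring C must be attached.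

## Retrosynthesis

**20 ⇒ 19 (C3'–CHO bond).** The aldehyde is the group least able to survive BBr3, BCl3, a ketene acetal or phenoxide chemistry, so it is introduced last, by electrophilic ortho-formylation of the C4' phenol of 19. C3' lies between the phenol and the ring ether oxygen and para to the methyl group; C5', the only other free carbon, has the C6' methyl as ortho neighbour. Ring B has no free carbon. The forward reaction must deliver one carbon at C3' without touching the lactone.

**19 ⇒ 18 (two O–CH3 bonds).** The C4' oxygen leaves the key step as a methyl ether and the C8 oxygen is a methyl ether from 5; both are removed together. Doing this before formylation keeps the aldehyde away from BBr3 and gives the formylation a free phenol as director. The C8 oxygen must stay masked until the lactone exists, otherwise two phenols (O6 and O8) could close the seven-membered ring.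

**18 ⇒ 17 (lactone C–O bond).** The seven-membered ring is opened at the ester, not at the ether. The reverse order (ester first, then an Ullmann-type ether closure) would put the most congested bond formation at the end. In 17 only O6 is free, so ring closure has one possible outcome.

**17 ⇒ 16 (O6–isopropyl and carboxyl–benzyl bonds).** Both groups fall to BCl3 in one operation while the two methyl ethers stay. A benzyl ester is chosen because it is cleaved by O–alkyl fission under acid; saponification of a 2,6-disubstituted benzoate would need hot hydroxide, which endangers ring C. The C6 phenol is never exposed to base next to the ester-activated ether, which closes off the Smiles pathway.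

**16 ⇒ 12 + 13 (C3'–C4' and C5'–C6' bonds; key step).** Ring A is taken apart into aryloxypyranone 12 and 1,1-dimethoxyethene (13). The neighbouring option, a preformed orsellinate joined to ring B by ether coupling, keeps the congested coupling; here the ether already exists before ring A does. The precursor is simpler by one benzene ring and two C–C bonds. The forward reaction needs one regiochemical outcome, methoxyl para to the ester, which the polarisation of the pyranone supplies.

**12 ⇒ 4 + 11 (pyranone C4–O bond).** The ether is cut next to the pyranone, where it can form by addition–elimination of phenoxide 11 on the vinylogous acid chloride 4. A chloride is preferred to a sulfonate because a phenoxide can attack a sulfonate at sulfur.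

**4 ⇒ 3 ⇒ 1 + 2.** The chloride comes from hydroxypyranone 3, and 3 from benzyl acetoacetate (1) and malonyl dichloride (2), which place ester, methyl and hydroxyl at pyranone C5, C6 and C4 in one condensation.

**11 ⇒ 10 ⇒ 9 ⇒ 6 + 7; 6 ⇒ 5.** The C7 phenol is unmasked from dimethyl ether 10 by nucleophilic demethylation; C7 is the only methoxyl para to the ketone. The isopropyl group of 10 is put on the single free hydroxyl of 9. Ring C of 9 comes from hydroquinone 6 and 3-methylbut-2-enoic acid (7): acylation can occur only at the one free ring carbon, and only one hydroxyl is ortho to it (via enone 8). Hydroquinone 6 is the reduction product of 5. No oxygen is introduced onto ring B at any stage.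

## Roads not taken

**Alternative 1:** Ring B is disconnected at C5–C6 and traced to a squaric ester. The mixed squarate A3 (methoxy and the ring A aryloxy group on the cyclobutenedione) would take up (E)-prop-1-enyllithium to give cyclobutenone A2. On heating, A2 opens to a dienylketene, six-electron closure forms C5–C6, and tautomerisation gives hydroquinone A1 with ring A already on the C7 oxygen.
- Merits: the diaryl ether again comes from an addition–elimination; all four ring B oxygens arrive in defined positions; A1 has both hydroquinone hydroxyls free for chromanone annulation and lactonisation, so the sequence to the depsidone core could be about half as long as the chosen one.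
- Weak points: the organolithium must choose between two similar carbonyls of A3 (the one vinylogous to the aryloxy group is favoured, but only by the difference in donor strength between aryloxy and methoxy); the aryloxy group can be displaced by a second addition–elimination; the benzoate of ring A must survive the organolithium; A1 is an oxidation-prone hydroquinone; ring A still needs the late formylation.
- Comparison: this road is shorter and builds the most substituted ring from scratch. The chosen plan sets against it that 5 supplies the same pattern with no regiochemical decision and that no carbanion meets an ester.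

**Alternative 2:** The lactone C–O bond and the two ring C bonds C4–C4a and O1–C2 are cut at once. In P2O5/MeSO3H the aryloxyhydroquinone acid A4 and 3-methylbut-2-enoic acid would lactonise at the C6 hydroxyl and annulate ring C in one pot to give the core dimethyl ether A5, which is the same structure as 18.
- Merits: the shortest endgame of all; the outcome is structurally enforced (only one hydroxyl is ortho to the ether, only one is ortho to the free carbon); xanthone formation, the usual fate of 2-aryloxybenzoic acids in this medium, is blocked because both positions ortho to the ether oxygen in ring B are oxygenated.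
- Weak points: ring A of A4 has two free, oxygen-activated carbons that compete for the acylium ion of the unsaturated acid; the hydroquinone can be O-acylated; and the whole difficulty moves into A4, whose congested ether must come from an Ullmann coupling or from alternative 1.
- Comparison: two ring-forming steps are saved against the chosen route. The chosen plan sets against this a stepwise assembly in which each ring closure has one possible course and the ether is formed under mild carbonate conditions.

**Alternative 3:** The C1'–carbonyl and carbonyl–O6 bonds are cut and the lactone carbon is traced to carbon monoxide. Zerovalent palladium (from Pd(OAc)2 and Xantphos) would insert into the C1'–I bond of iodo ether A6, CO would insert, and the C6 phenol would capture the acyl to give A7, the target as its dimethyl ether.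
- Merits: the aldehyde is in place before the lactone, so there is no late formylation and no ester to unmask; A7 is one deprotection from 20; the ether of A6 could come from a fluoride activated by the ortho formyl group.
- Weak points: oxidative addition at an iodide flanked by aryloxy and methyl is slow; the aldehyde can be decarbonylated or reduced under CO and palladium; hydrodeiodination competes; and A6 needs a hexasubstituted ring A (iodine, aryloxy, formyl, methoxy, methyl) built by classical arene substitution with its own regiochemical problems.
- Comparison: the endgame is better than the chosen one. The chosen plan sets against it that ring A arises in one cycloaddition from acyclic commercial pieces, leaving only the position of the formyl group to be decided.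

Key step: step 8

Remark on the chemistry: 20 has no stereogenic centre; the only chiral species on the route is the bridged cycloadduct 14, which forms as a racemate, is not isolated, and loses both centres on extrusion of CO2.

## Route

Step 1
Reactants: 1 benzyl acetoacetate; 2 malonyl dichloride
Product: 3 benzyl 4-hydroxy-6-methyl-2-oxo-2H-pyran-5-carboxylate
Conditions: neat, 20 → 50 °C, HCl swept out with N2
Reagents that add atoms: none
Why: Malonyl dichloride acylates the β-keto ester twice, at the α-carbon and at the enol oxygen of the acetyl group, which closes the 4-hydroxy-2-pyranone with the ester at C5 and the methyl at C6; the condensation is established for acetoacetic esters and a benzyl ester is inert to the HCl set free.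

Step 2
Reactants: 3 benzyl 4-hydroxy-6-methyl-2-oxo-2H-pyran-5-carboxylate
Product: 4 benzyl 4-chloro-6-methyl-2-oxo-2H-pyran-5-carboxylate
Conditions: POCl3, Et3N, toluene, 80 °C
Reagents that add atoms: phosphoryl chloride, O=P(Cl)(Cl)Cl
Why: Deoxychlorination of the vinylogous acid is the standard way from 4-hydroxy-2-pyranones to 4-chloro-2-pyranones; the chloride is chosen over a sulfonate because a phenoxide can attack it only at carbon.

Step 3
Reactants: 5 coenzyme Q0 (2,3-dimethoxy-5-methyl-1,4-benzoquinone)
Product: 6 2,3-dimethoxy-5-methylbenzene-1,4-diol
Conditions: Na2S2O4, EtOAc/H2O, rt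
Reagents that add atoms: none
Why: Dithionite reduction of a benzoquinone to its hydroquinone; the product is used at once to avoid reoxidation.

Step 4
Reactants: 6 2,3-dimethoxy-5-methylbenzene-1,4-diol; 7 3-methylbut-2-enoic acid
Product: 9 6-hydroxy-7,8-dimethoxy-2,2,5-trimethylchroman-4-one, via aryl enone 8 (not isolated)
Conditions: P2O5, MeSO3H, 70 °C
Reagents that add atoms: none
Why: Friedel–Crafts acylation at the only unsubstituted ring carbon gives enone 8, and oxa-Michael addition of the one hydroxyl ortho to the acyl group closes ring C; the other hydroxyl, next to the methyl group, cannot cyclise, as in the known annulation of trimethylhydroquinone with the same acid.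

Step 5
Reactants: 9 6-hydroxy-7,8-dimethoxy-2,2,5-trimethylchroman-4-one
Product: 10 6-isopropoxy-7,8-dimethoxy-2,2,5-trimethylchroman-4-one
Conditions: 2-bromopropane, K2CO3, DMF, 60 °C
Reagents that add atoms: 2-bromopropane, CC(C)Br
Why: Williamson etherification of the single free phenol; the isopropyl ether is inert to thiolate and is later removed by BCl3 without loss of methyl ethers.

Step 6
Reactants: 10 6-isopropoxy-7,8-dimethoxy-2,2,5-trimethylchroman-4-one
Product: 11 7-hydroxy-6-isopropoxy-8-methoxy-2,2,5-trimethylchroman-4-one
Conditions: NaSEt, DMF, 100 °C; then 1 M HCl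
Reagents that add atoms: none
Why: SN2 demethylation by thiolate selects the C7 methoxyl because it is para to the C4 ketone (its phenoxide is the best leaving group) and is twisted out of plane by two ortho oxygens, as in the 4-demethylation of 3,4,5-trimethoxyaryl carbonyl compounds. The C8 methoxyl is meta to the ketone, the secondary isopropyl ether resists SN2 attack, and the phenoxide formed deactivates the ring against a second cleavage.

Step 7
Reactants: 4 benzyl 4-chloro-6-methyl-2-oxo-2H-pyran-5-carboxylate; 11 7-hydroxy-6-isopropoxy-8-methoxy-2,2,5-trimethylchroman-4-one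
Product: 12 benzyl 4-[(6-isopropoxy-8-methoxy-2,2,5-trimethyl-4-oxochroman-7-yl)oxy]-6-methyl-2-oxo-2H-pyran-5-carboxylate
Conditions: K2CO3, MeCN, 50 °C
Reagents that add atoms: none
Why: Addition–elimination of the phenoxide at pyranone C4, as known for 4-halo-6-methyl-2-pyranones and 4-chlorocoumarins with phenols. Additions of the phenoxide at pyranone C6 or C2 are reversible, whereas attack at C4 expels chloride, so the hindered ether forms without a metal.

Step 8
Reactants: 12 benzyl 4-[(6-isopropoxy-8-methoxy-2,2,5-trimethyl-4-oxochroman-7-yl)oxy]-6-methyl-2-oxo-2H-pyran-5-carboxylate; 13 1,1-dimethoxyethene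
Product: 16 benzyl 2-[(6-isopropoxy-8-methoxy-2,2,5-trimethyl-4-oxochroman-7-yl)oxy]-4-methoxy-6-methylbenzoate, via bridged lactone adduct 14 (not isolated), via dimethoxycyclohexadiene 15 (not isolated)
Conditions: 13 (5 equiv), toluene, 120 °C, sealed tube
Reagents that add atoms: none
Why: Inverse-electron-demand Diels–Alder reaction of a 2-pyranone-5-carboxylate with a ketene acetal followed by retro-[4+2] loss of CO2 (an Alder–Rickert-type sequence), a known route to 4-alkoxybenzoates. The electron-rich CH2 terminus of 13 bonds to pyranone C6, made electrophilic by both the C5 ester and the lactone carbonyl, and the acetal carbon bonds to pyranone C3, the β-carbon of the C4 aryloxy enol ether, giving the 2-oxabicyclo[2.2.2]octenone 14; bond formation may be asynchronous or stepwise through a zwitterion with the same outcome. Cycloreversion of 14 expels CO2 to give diene 15, and 1,2-elimination of methanol across the former dienophile carbons aromatises it. Ring A is therefore closed by an intermolecular [4+2] cycloaddition that forms C3'–C4' and C5'–C6', not by a cyclisation. The two bridgehead centres of 14 arise as a racemic pair and vanish in the next event, so no stereocontrol is needed. The selectivity required is regiochemical, methoxyl para to the ester, and it is secured because the ester, the lactone carbonyl and the aryloxy donor all polarise the diene in the same sense. The ring C ketone, the benzyl ester and the fully substituted ring B offer 13 no reactive π-system, and the excess of 13 covers the part consumed by the methanol set free.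

Step 9
Reactants: 16 benzyl 2-[(6-isopropoxy-8-methoxy-2,2,5-trimethyl-4-oxochroman-7-yl)oxy]-4-methoxy-6-methylbenzoate
Product: 17 2-[(6-hydroxy-8-methoxy-2,2,5-trimethyl-4-oxochroman-7-yl)oxy]-4-methoxy-6-methylbenzoic acid
Conditions: BCl3, pentamethylbenzene, CH2Cl2, −78 → 0 °C; then H2O
Reagents that add atoms: none
Why: BCl3 cleaves isopropyl aryl ethers and benzyl esters by O–alkyl fission at temperatures at which aryl methyl ethers without an ortho carbonyl or ortho boron-bound oxygen survive, and pentamethylbenzene traps the benzyl cation before it can alkylate ring A. Acid is used because the free C6 phenol beside the ether would be open to Smiles rearrangement under base.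

Step 10
Reactants: 17 2-[(6-hydroxy-8-methoxy-2,2,5-trimethyl-4-oxochroman-7-yl)oxy]-4-methoxy-6-methylbenzoic acid
Product: 18 depsidone dimethyl ether (seven-membered lactone from the C1' carboxyl to O6; 4'-methoxy, 6'-methyl, 8-methoxy)
Conditions: (CF3CO)2O, toluene, rt
Reagents that add atoms: none
Why: Mixed-anhydride lactonisation, the usual closure of depsidones from 2-(2-hydroxyaryloxy)benzoic acids; only O6 is free, so the ring can close one way, and ring B has no free carbon at which the acyl cation could form a xanthone.

Step 11
Reactants: 18 depsidone dimethyl ether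
Product: 19 depsidone diphenol (3'-deformyl target; 4'-hydroxy, 8-hydroxy)
Conditions: BBr3, CH2Cl2, −78 °C → rt; then H2O
Reagents that add atoms: none
Why: BBr3 cleaves both aryl methyl ethers, the C8 ether (flanked by two oxygens) fastest, while aryl lactones of depsidones and chromanone ketones tolerate the reagent; should ring C open at O1–C2 it recloses by oxa-Michael addition, since only O1 is ortho to the acyl group.

Step 12
Reactants: 19 depsidone diphenol
Product: 20 target depsidone (3'-formyl-4',8-dihydroxy)
Conditions: Cl2CHOMe, TiCl4, CH2Cl2, −10 → 0 °C; then 1 M HCl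
Reagents that add atoms: dichloromethyl methyl ether, COC(Cl)Cl; water, O
Why: Rieche ortho-formylation of a phenol through its titanium phenoxide. C3' lies between the phenol and the ring ether oxygen and para to the methyl group, the position attacked in 4-hydroxy-2-oxyaryl carbonyl systems (orsellinates to haematommates, 7-hydroxycoumarins to 8-formyl derivatives), whereas C5' is shielded by the ortho methyl group and ring B has no free carbon.

## Compound list

1 | benzyl acetoacetate (benzyl 3-oxobutanoate) | CC(=O)CC(=O)OCc1ccccc1 | starting material
2 | malonyl dichloride | O=C(Cl)CC(=O)Cl | starting material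
3 | benzyl 4-hydroxy-6-methyl-2-oxo-2H-pyran-5-carboxylate | CC1=C(C(=O)OCc2ccccc2)C(O)=CC(=O)O1 | intermediate
4 | benzyl 4-chloro-6-methyl-2-oxo-2H-pyran-5-carboxylate | CC1=C(C(=O)OCc2ccccc2)C(Cl)=CC(=O)O1 | intermediate
5 | coenzyme Q0 (2,3-dimethoxy-5-methyl-1,4-benzoquinone) | COC1=C(OC)C(=O)C(C)=CC1=O | starting material
6 | 2,3-dimethoxy-5-methylbenzene-1,4-diol | COc1c(OC)c(O)c(C)cc1O | intermediate
7 | 3-methylbut-2-enoic acid | CC(C)=CC(=O)O | starting material
8 | 1-(2,5-dihydroxy-3,4-dimethoxy-6-methylphenyl)-3-methylbut-2-en-1-one | COc1c(OC)c(O)c(C)c(C(=O)C=C(C)C)c1O | intermediate (not isolated)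
9 | 6-hydroxy-7,8-dimethoxy-2,2,5-trimethylchroman-4-one | COc1c(OC)c(O)c(C)c2C(=O)CC(C)(C)Oc12 | intermediate
10 | 6-isopropoxy-7,8-dimethoxy-2,2,5-trimethylchroman-4-one | COc1c(OC)c(OC(C)C)c(C)c2C(=O)CC(C)(C)Oc12 | intermediate
11 | 7-hydroxy-6-isopropoxy-8-methoxy-2,2,5-trimethylchroman-4-one | COc1c(O)c(OC(C)C)c(C)c2C(=O)CC(C)(C)Oc12 | intermediate
12 | benzyl 4-[(6-isopropoxy-8-methoxy-2,2,5-trimethyl-4-oxochroman-7-yl)oxy]-6-methyl-2-oxo-2H-pyran-5-carboxylate | CC1=C(C(=O)OCc2ccccc2)C(Oc2c(OC(C)C)c(C)c3C(=O)CC(C)(C)Oc3c2OC)=CC(=O)O1 | intermediate
13 | 1,1-dimethoxyethene | C=C(OC)OC | starting material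
14 | benzyl 5-[(6-isopropoxy-8-methoxy-2,2,5-trimethyl-4-oxochroman-7-yl)oxy]-8,8-dimethoxy-1-methyl-3-oxo-2-oxabicyclo[2.2.2]oct-5-ene-6-carboxylate (racemic; one enantiomer drawn; the relative configuration of the bridgeheads is fixed by the bicycle) | O=C(OCc1ccccc1)C1=C(Oc3c(OC(C)C)c(C)c4C(=O)CC(C)(C)Oc4c3OC)[C@@H]2C(=O)O[C@@]1(C)CC2(OC)OC | intermediate (not isolated)
15 | benzyl 6-[(6-isopropoxy-8-methoxy-2,2,5-trimethyl-4-oxochroman-7-yl)oxy]-4,4-dimethoxy-2-methylcyclohexa-1,5-diene-1-carboxylate | O=C(OCc1ccccc1)C1=C(C)CC(OC)(OC)C=C1Oc1c(OC(C)C)c(C)c2C(=O)CC(C)(C)Oc2c1OC | intermediate (not isolated)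
16 | benzyl 2-[(6-isopropoxy-8-methoxy-2,2,5-trimethyl-4-oxochroman-7-yl)oxy]-4-methoxy-6-methylbenzoate | O=C(OCc1ccccc1)c1c(C)cc(OC)cc1Oc1c(OC(C)C)c(C)c2C(=O)CC(C)(C)Oc2c1OC | intermediate
17 | 2-[(6-hydroxy-8-methoxy-2,2,5-trimethyl-4-oxochroman-7-yl)oxy]-4-methoxy-6-methylbenzoic acid | OC(=O)c1c(C)cc(OC)cc1Oc1c(O)c(C)c2C(=O)CC(C)(C)Oc2c1OC | intermediate
18 | depsidone dimethyl ether (lactone of 17 between the C1' carboxyl and O6; 4'-methoxy, 8-methoxy) | Cc1cc(OC)cc2c1C(=O)Oc1c(C)c3c(c(OC)c1O2)OC(C)(C)CC3=O | intermediate
19 | depsidone diphenol (3'-deformyl target; 4'-hydroxy, 8-hydroxy) | Cc1cc(O)cc2c1C(=O)Oc1c(C)c3c(c(O)c1O2)OC(C)(C)CC3=O | intermediate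
20 | CNP0271978.0 (3'-formyl-4',8-dihydroxy depsidone) | Cc1cc(O)c(C=O)c2c1C(=O)Oc1c(C)c3c(c(O)c1O2)OC(C)(C)CC3=O | target

## Step count and least certain steps

Total: 12 steps. Longest linear sequence: 10 steps (5 → 20, steps 3 to 12); the pyranone arm (steps 1 and 2) joins at step 7.

**Step 8 (key step).** The cycloaddition may be too slow at temperatures the ketene acetal tolerates. The aryloxy donor at pyranone C4 and the methyl at C6 raise the diene LUMO and shield C6, so 13 could be lost by oligomerisation or by adding the methanol set free before the diene is consumed; stalling before aromatisation is also possible. Fallback: activate the diene instead of forcing the conditions. Setting out from 12, bromination at pyranone C3 (N-bromosuccinimide, MeCN) should give benzyl 3-bromo-4-[(6-isopropoxy-8-methoxy-2,2,5-trimethyl-4-oxochroman-7-yl)oxy]-6-methyl-2-oxo-2H-pyran-5-carboxylate F1; 3-halo-2-pyranones are more reactive dienes with the same polarisation. Cycloaddition of F1 with 13 should give benzyl 3-bromo-2-[(6-isopropoxy-8-methoxy-2,2,5-trimethyl-4-oxochroman-7-yl)oxy]-4-methoxy-6-methylbenzoate F2. Hydrodebromination (Pd(PPh3)4, HCO2Na, DMF, 100 °C) leaves the benzyl ester intact and comes back to the route at 16.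

**Step 12.** Site selectivity may be poor, with attack at C5' (ortho to the phenol, para to the ring ether oxygen) competing with attack at C3'. Fallback: carry the position as a halogen through the key step. Setting out from 12 and passing through F1 and F2 as described for step 8, BCl3 with pentamethylbenzene should give 3-bromo-2-[(6-hydroxy-8-methoxy-2,2,5-trimethyl-4-oxochroman-7-yl)oxy]-4-methoxy-6-methylbenzoic acid F3, and (CF3CO)2O should give the 3'-bromo depsidone dimethyl ether F4. Reductive carbonylation (zerovalent palladium from Pd(OAc)2 and di(1-adamantyl)-n-butylphosphine, CO/H2, TMEDA, toluene, 100 °C) should give the 3'-formyl depsidone dimethyl ether F5, and BBr3 then comes back to the route at 20. The formyl carbon then stands where pyranone C3 stood, without any choice between C3' and C5'.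

**Step 7.** The doubly ortho-substituted, para-acyl phenoxide is a weak nucleophile; slow substitution would let carbonate or traces of hydroxide open the pyranone at C6 or C2 or hydrolyse 4 back to 3. Fallback: form the same bond by cross-coupling instead of addition–elimination. Setting out from 4 and 11, zerovalent palladium from Pd2(dba)3 with 2-(di-tert-butylphosphino)-2',4',6'-triisopropylbiphenyl and K3PO4 in toluene at 80 °C (oxidative addition into the C4–Cl bond, C–O reductive elimination) comes back to the route at 12 without a new compound; the insoluble base keeps the concentration of free phenoxide low.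

**Step 6.** Selectivity may be lost by cleavage of the C8 methoxyl as well, or the thiolate may open ring C by retro-oxa-Michael reaction followed by conjugate addition. Fallback: differentiate O7 by a neighbouring-group effect and by acidity. Setting out from 9, BCl3 (CH2Cl2, 0 °C) should cleave only the methoxyl next to the free hydroxyl, through the cyclic borate, to give 6,7-dihydroxy-8-methoxy-2,2,5-trimethylchroman-4-one F6. Benzylation of the more acidic, para-acyl C7 hydroxyl (BnBr, NaHCO3, DMF) should give 7-(benzyloxy)-6-hydroxy-8-methoxy-2,2,5-trimethylchroman-4-one F7. Isopropylation as in step 5 should give 7-(benzyloxy)-6-isopropoxy-8-methoxy-2,2,5-trimethylchroman-4-one F8, and hydrogenolysis (H2, Pd/C, EtOAc) comes back to the route at 11.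

## Further compounds

F1 | step 8 | benzyl 3-bromo-4-[(6-isopropoxy-8-methoxy-2,2,5-trimethyl-4-oxochroman-7-yl)oxy]-6-methyl-2-oxo-2H-pyran-5-carboxylate | O=C(OCc1ccccc1)C1=C(C)OC(=O)C(Br)=C1Oc1c(OC(C)C)c(C)c2C(=O)CC(C)(C)Oc2c1OC
F2 | step 8 | benzyl 3-bromo-2-[(6-isopropoxy-8-methoxy-2,2,5-trimethyl-4-oxochroman-7-yl)oxy]-4-methoxy-6-methylbenzoate | O=C(OCc1ccccc1)c1c(C)cc(OC)c(Br)c1Oc1c(OC(C)C)c(C)c2C(=O)CC(C)(C)Oc2c1OC
F3 | step 12 | 3-bromo-2-[(6-hydroxy-8-methoxy-2,2,5-trimethyl-4-oxochroman-7-yl)oxy]-4-methoxy-6-methylbenzoic acid | OC(=O)c1c(C)cc(OC)c(Br)c1Oc1c(O)c(C)c2C(=O)CC(C)(C)Oc2c1OC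
F4 | step 12 | 3'-bromo depsidone dimethyl ether (4'-methoxy, 8-methoxy) | Cc1cc(OC)c(Br)c2c1C(=O)Oc1c(C)c3c(c(OC)c1O2)OC(C)(C)CC3=O
F5 | step 12 | 3'-formyl depsidone dimethyl ether (4'-methoxy, 8-methoxy) | Cc1cc(OC)c(C=O)c2c1C(=O)Oc1c(C)c3c(c(OC)c1O2)OC(C)(C)CC3=O
F0 | step 7 | none | none
F6 | step 6 | 6,7-dihydroxy-8-methoxy-2,2,5-trimethylchroman-4-one | COc1c(O)c(O)c(C)c2C(=O)CC(C)(C)Oc12
F7 | step 6 | 7-(benzyloxy)-6-hydroxy-8-methoxy-2,2,5-trimethylchroman-4-one | COc1c(OCc3ccccc3)c(O)c(C)c2C(=O)CC(C)(C)Oc12
F8 | step 6 | 7-(benzyloxy)-6-isopropoxy-8-methoxy-2,2,5-trimethylchroman-4-one | COc1c(OCc3ccccc3)c(OC(C)C)c(C)c2C(=O)CC(C)(C)Oc12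
A1 | alternative 1 | methyl 2-(2,5-dihydroxy-6-methoxy-3-methylphenoxy)-4-methoxy-6-methylbenzoate | COC(=O)c1c(C)cc(OC)cc1Oc1c(O)c(C)cc(O)c1OC
A2 | alternative 1 | methyl 2-({3-hydroxy-2-methoxy-4-oxo-3-[(E)-prop-1-en-1-yl]cyclobut-1-en-1-yl}oxy)-4-methoxy-6-methylbenzoate (racemic) | COC(=O)c1c(C)cc(OC)cc1OC1=C(OC)C(O)(/C=C/C)C1=O
A3 | alternative 1 | methyl 4-methoxy-2-[(2-methoxy-3,4-dioxocyclobut-1-en-1-yl)oxy]-6-methylbenzoate | COC(=O)c1c(C)cc(OC)cc1OC1=C(OC)C(=O)C1=O
A4 | alternative 2 | 2-(2,5-dihydroxy-6-methoxy-3-methylphenoxy)-4-methoxy-6-methylbenzoic acid | OC(=O)c1c(C)cc(OC)cc1Oc1c(O)c(C)cc(O)c1OC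
A5 | alternative 2 | 3'-deformyl depsidone core as its 4',8-dimethyl ether | Cc1cc(OC)cc2c1C(=O)Oc1c(C)c3c(c(OC)c1O2)OC(C)(C)CC3=O
A6 | alternative 3 | 2-[(6-hydroxy-8-methoxy-2,2,5-trimethyl-4-oxochroman-7-yl)oxy]-3-iodo-6-methoxy-4-methylbenzaldehyde | Cc1cc(OC)c(C=O)c(Oc2c(O)c(C)c3C(=O)CC(C)(C)Oc3c2OC)c1I
A7 | alternative 3 | target as its 4',8-dimethyl ether | Cc1cc(OC)c(C=O)c2c1C(=O)Oc1c(C)c3c(c(OC)c1O2)OC(C)(C)CC3=O
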